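**Plan**

- Retrosynthesis: the enone Cα–Cβ bond is cut first (Claisen–Schmidt), giving a benzofuran aldehyde and an acetophenone. The C3'–prenyl bond and the free 4'-OH are traced back together to a 4'-O-(1,1-dimethylallyl) ether (aromatic Claisen rearrangement).
- The dihydrofuran ring (O1, C2, C3, C3a, C7a) is not built directly. Its exocyclic C(CH3)2OH carbon on C2 sits one bond from O1, which marks a 1,2-shift of the aryl ether oxygen. The ring is therefore traced back to the pyran ring of a trans-3,4-dioxygenated 2,2-dimethylchroman, in which that carbon is ring atom C2.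
- Forward, benzofuran half: chromene nitrile → epoxide → trans hydroxy ether → ring contraction (six to five) → ether cleavage → aldehyde.
- Forward, acetophenone half and union: resacetophenone → tertiary propargyl ether → 1,1-dimethylallyl ether; aldol condensation joins the halves; the Claisen rearrangement ends the route.
- Stereochemistry: catalyst-controlled epoxidation sets (3S,4S); the SN2 opening inverts C4 and the ring contraction inverts C3, which gives the trans-(2R,3R) pair. The E-alkene is the thermodynamic outcome of the condensation.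

Key step: step 3

Remark: 2,2-dimethyl-2H-chromene-6-carbonitrile (1) is taken as a purchasable starting material, and the (S,S)-salen manganese catalyst is taken to deliver the (3S,4S)-epoxide, as expected for a cis-olefin conjugated to an arene.

**Route**

Step 1
Reactants: 1 2,2-dimethyl-2H-chromene-6-carbonitrile
Product: 2 (3S,4S)-3,4-epoxy-2,2-dimethylchromane-6-carbonitrile
Conditions: (S,S)-N,N'-bis(3,5-di-tert-butylsalicylidene)-1,2-cyclohexanediaminomanganese chloride (cat.), aq. NaOCl (pH 11.3), 4-phenylpyridine N-oxide (cat.), CH2Cl2, 0 °C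
Reagents that add atoms: sodium hypochlorite, [Na+].[O-]Cl
Why: Jacobsen–Katsuki epoxidation of a cis-disubstituted, arene-conjugated olefin, the best substrate class for this catalyst; the (S,S)-ligand should direct oxygen transfer to the face that gives the (3S,4S)-epoxide, so both stereocentres are set under catalyst control.

Step 2
Reactants: 2 (3S,4S)-3,4-epoxy-2,2-dimethylchromane-6-carbonitrile
Product: 3 (3S,4R)-3-hydroxy-4-[(4-methoxybenzyl)oxy]-2,2-dimethylchromane-6-carbonitrile
Conditions: 4-methoxybenzyl alcohol (5 equiv), NaH (0.3 equiv), THF, 0 → 50 °C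
Reagents that add atoms: 4-methoxybenzyl alcohol, COc1ccc(CO)cc1
Why: base-catalysed SN2 alcoholysis of the epoxide; the alkoxide should attack benzylic C4 with inversion (C3 is shielded by the adjacent gem-dimethyl carbon), so C4 becomes R, C3 (S) is untouched and the trans hydroxy ether results, while proton transfer from the alcohol regenerates the alkoxide.

Step 3
Reactants: 3 (3S,4R)-3-hydroxy-4-[(4-methoxybenzyl)oxy]-2,2-dimethylchromane-6-carbonitrile
Product: 6 (2R,3R)-2-(2-hydroxypropan-2-yl)-3-[(4-methoxybenzyl)oxy]-2,3-dihydro-1-benzofuran-5-carbonitrile, via C3 triflate 4 (not isolated), via bridged oxiranium triflate 5 (not isolated)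
Conditions: Tf2O (1.3 equiv), 2,6-lutidine (3 equiv), CH2Cl2, −78 → −40 °C; then THF/H2O (2:1), 0 → 25 °C
Reagents that add atoms: triflic anhydride, O=S(=O)(C(F)(F)F)OS(=O)(=O)C(F)(F)F (its CF3SO2 unit is carried only by 4 and 5); water, O
Why: O-triflation gives 4, in whose half-chair both trans substituents should sit pseudo-equatorially, so that the C3–OTf bond is antiperiplanar to the ring C2–O1 bond; the aryl ether oxygen displaces triflate from the rear (inversion at C3) to give the bridged oxiranium ion 5, whose positive charge rests largely on the gem-dimethyl carbon, and water opens 5 at that tertiary carbon, cleaving C2–O1. The net event is a 1,2-shift of O1 that turns the pyran ring into the dihydrofuran ring and the old ring carbon C2 into the exocyclic C(CH3)2OH group; the closest known reaction type is the anchimerically assisted ring contraction of 3-hydroxy-2,2-dimethylchromans and of equatorial pyranoside 2-triflates on activation of the hydroxyl (sulfonylation, DAST or Mitsunobu conditions). The five-membered ring is closed through the O1–C3 bond by an intramolecular SN2 displacement (3-exo-tet with respect to the transient oxirane), and it is set free when the exocyclic O–CMe2 bond of 5 breaks. The new C2 stereocentre of the benzofuran (old C3, S) is set by stereospecific inversion to R, the old C4 (R) is not touched and becomes C3 (R), so the trans-(2R,3R) pair follows from the trans-(3S,4R) arrangement of 3. The step needs migration of O1 and not of the C4–C4a aryl bond or of the C4 oxygen, and capture by water and not loss of a methyl proton: the diequatorial conformer aligns O1 while the arene π-system lies in the ring plane and cannot bridge, the benzylic oxygen is a non-acylating ether gauche to the leaving group, C3 is neopentyl and closed to external SN2, and water is present in large excess once the triflate is formed.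

Step 4
Reactants: 6 (2R,3R)-2-(2-hydroxypropan-2-yl)-3-[(4-methoxybenzyl)oxy]-2,3-dihydro-1-benzofuran-5-carbonitrile
Product: 7 (2R,3R)-3-hydroxy-2-(2-hydroxypropan-2-yl)-2,3-dihydro-1-benzofuran-5-carbonitrile
Conditions: DDQ (1.3 equiv), CH2Cl2/pH 7 phosphate buffer (10:1), 0 °C → rt
Reagents that add atoms: none
Why: oxidative cleavage of a 4-methoxybenzyl ether (hydride abstraction from the anisyl CH2, hydrolysis of the oxocarbenium ion); the electron-poor cyanoarene and the tertiary alcohol should be inert, the trans arrangement disfavours acetal formation with the tertiary hydroxyl, and no stereocentre is touched.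

Step 5
Reactants: 7 (2R,3R)-3-hydroxy-2-(2-hydroxypropan-2-yl)-2,3-dihydro-1-benzofuran-5-carbonitrile
Product: 9 (2R,3R)-3-hydroxy-2-(2-hydroxypropan-2-yl)-2,3-dihydro-1-benzofuran-5-carbaldehyde, via N-aluminated aldimine 8 (not isolated)
Conditions: iBu2AlH (4 equiv), CH2Cl2, −78 → −20 °C; then aq. potassium sodium tartrate, rt
Reagents that add atoms: water, O
Why: partial reduction of a nitrile with DIBAL-H; one hydride adds to give the N-aluminated aldimine, which is not reduced further at low temperature and is hydrolysed to the aldehyde on near-neutral work-up, while two equivalents of hydride are consumed by the hydroxyl groups, whose stereocentres are not affected.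

Step 6
Reactants: 10 1-(2,4-dihydroxyphenyl)ethan-1-one (2,4-dihydroxyacetophenone); 11 3-chloro-3-methylbut-1-yne
Product: 12 1-[2-hydroxy-4-(2-methylbut-3-yn-2-yloxy)phenyl]ethan-1-one
Conditions: K2CO3 (2 equiv), KI (cat.), CuI (cat.), acetone, reflux
Reagents that add atoms: none
Why: copper-assisted O-alkylation of a phenol with a tertiary propargylic chloride; only the free 4-OH should react, because the 2-OH is held in a hydrogen bond to the acetyl group.

Step 7
Reactants: 12 1-[2-hydroxy-4-(2-methylbut-3-yn-2-yloxy)phenyl]ethan-1-one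
Product: 13 1-[2-hydroxy-4-(2-methylbut-3-en-2-yloxy)phenyl]ethan-1-one
Conditions: H2 (1 atm), Pd/CaCO3 poisoned with Pb(OAc)2 (Lindlar catalyst), quinoline, EtOAc, rt
Reagents that add atoms: none
Why: Lindlar semi-hydrogenation of a terminal alkyne; the poisoned catalyst should stop at the alkene and leave the aryl ketone and the tertiary allylic C–O bond intact.

Step 8
Reactants: 9 (2R,3R)-3-hydroxy-2-(2-hydroxypropan-2-yl)-2,3-dihydro-1-benzofuran-5-carbaldehyde; 13 1-[2-hydroxy-4-(2-methylbut-3-en-2-yloxy)phenyl]ethan-1-one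
Product: 15 (E)-1-[2-hydroxy-4-(2-methylbut-3-en-2-yloxy)phenyl]-3-[(2R,3R)-3-hydroxy-2-(2-hydroxypropan-2-yl)-2,3-dihydro-1-benzofuran-5-yl]prop-2-en-1-one, via β-hydroxy ketone 14 (not isolated)
Conditions: KOH (50% aq., 10 equiv), EtOH, 0 °C → rt; then aq. NH4Cl to pH 6–7 at 0 °C
Reagents that add atoms: none
Why: Claisen–Schmidt condensation; with the 4'-oxygen capped as an ether the methyl ketone enolate adds to the non-enolisable aldehyde and E1cB dehydration of the aldol gives the conjugated E-enone, while the two carbinol centres carry no acidic hydrogen and cannot epimerise in base.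

Step 9
Reactants: 15 (E)-1-[2-hydroxy-4-(2-methylbut-3-en-2-yloxy)phenyl]-3-[(2R,3R)-3-hydroxy-2-(2-hydroxypropan-2-yl)-2,3-dihydro-1-benzofuran-5-yl]prop-2-en-1-one
Product: 17 paratocarpin G, (E)-1-[2,4-dihydroxy-3-(3-methylbut-2-en-1-yl)phenyl]-3-[(2R,3R)-3-hydroxy-2-(2-hydroxypropan-2-yl)-2,3-dihydro-1-benzofuran-5-yl]prop-2-en-1-one, via cyclohexadienone tautomer 16 (not isolated)
Conditions: degassed PhMe, 120 °C (sealed tube)
Reagents that add atoms: none
Why: aromatic Claisen rearrangement of a tertiary allyl aryl ether; the [3,3] shift joins the terminal CH2 to C3' and delivers the 3-methylbut-2-enyl group, the chelate between 2'-OH and the carbonyl fixes the bond pattern of the ring so that C3' and not C5' should be the terminus, and tautomerisation of the dienone frees the 4'-OH, with no stereocentre involved.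

**Compound list**

1 | 2,2-dimethyl-2H-chromene-6-carbonitrile | CC1(C)C=Cc2cc(C#N)ccc2O1 | starting material
2 | (3S,4S)-3,4-epoxy-2,2-dimethylchromane-6-carbonitrile | CC1(C)Oc2ccc(C#N)cc2[C@@H]2O[C@H]12 | intermediate
3 | (3S,4R)-3-hydroxy-4-[(4-methoxybenzyl)oxy]-2,2-dimethylchromane-6-carbonitrile | CC1(C)Oc2ccc(C#N)cc2[C@@H](OCc2ccc(OC)cc2)[C@@H]1O | intermediate
4 | (3S,4R)-6-cyano-4-[(4-methoxybenzyl)oxy]-2,2-dimethylchroman-3-yl trifluoromethanesulfonate | CC1(C)Oc2ccc(C#N)cc2[C@@H](OCc2ccc(OC)cc2)[C@@H]1OS(=O)(=O)C(F)(F)F | intermediate (not isolated)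
5 | bridged oxiranium ion (O1 bonded to the aryl carbon, to the CMe2 carbon and to the former C3; 4-methoxybenzyloxy group on the benzylic carbon), triflate salt | N#Cc1ccc2c(c1)[C@@H](OCc1ccc(OC)cc1)[C@@H]1C(C)(C)[O+]12.[O-]S(=O)(=O)C(F)(F)F | intermediate (not isolated)
6 | (2R,3R)-2-(2-hydroxypropan-2-yl)-3-[(4-methoxybenzyl)oxy]-2,3-dihydro-1-benzofuran-5-carbonitrile | N#Cc1ccc2c(c1)[C@@H](OCc1ccc(OC)cc1)[C@H](C(C)(C)O)O2 | intermediate
7 | (2R,3R)-3-hydroxy-2-(2-hydroxypropan-2-yl)-2,3-dihydro-1-benzofuran-5-carbonitrile | N#Cc1ccc2c(c1)[C@@H](O)[C@H](C(C)(C)O)O2 | intermediate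
8 | aldimine of 9 (N-aluminated in the flask, drawn as the free imine) | N=Cc1ccc2c(c1)[C@@H](O)[C@H](C(C)(C)O)O2 | intermediate (not isolated)
9 | (2R,3R)-3-hydroxy-2-(2-hydroxypropan-2-yl)-2,3-dihydro-1-benzofuran-5-carbaldehyde | O=Cc1ccc2c(c1)[C@@H](O)[C@H](C(C)(C)O)O2 | intermediate
10 | 1-(2,4-dihydroxyphenyl)ethan-1-one | CC(=O)c1ccc(O)cc1O | starting material
11 | 3-chloro-3-methylbut-1-yne | C#CC(C)(C)Cl | starting material
12 | 1-[2-hydroxy-4-(2-methylbut-3-yn-2-yloxy)phenyl]ethan-1-one | CC(=O)c1ccc(OC(C)(C)C#C)cc1O | intermediate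
13 | 1-[2-hydroxy-4-(2-methylbut-3-en-2-yloxy)phenyl]ethan-1-one | CC(=O)c1ccc(OC(C)(C)C=C)cc1O | intermediate
14 | 3-hydroxy-1-[2-hydroxy-4-(2-methylbut-3-en-2-yloxy)phenyl]-3-[(2R,3R)-3-hydroxy-2-(2-hydroxypropan-2-yl)-2,3-dihydro-1-benzofuran-5-yl]propan-1-one (both epimers at the new carbinol carbon) | C=CC(C)(C)Oc1ccc(C(=O)CC(O)c2ccc3c(c2)[C@@H](O)[C@H](C(C)(C)O)O3)c(O)c1 | intermediate (not isolated)
15 | (E)-1-[2-hydroxy-4-(2-methylbut-3-en-2-yloxy)phenyl]-3-[(2R,3R)-3-hydroxy-2-(2-hydroxypropan-2-yl)-2,3-dihydro-1-benzofuran-5-yl]prop-2-en-1-one | C=CC(C)(C)Oc1ccc(C(=O)/C=C/c2ccc3c(c2)[C@@H](O)[C@H](C(C)(C)O)O3)c(O)c1 | intermediate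
16 | 6-(3-methylbut-2-enyl)cyclohexa-2,4-dien-1-one tautomer of 17 (ring carbon bearing the prenyl group is sp3, either configuration) | CC(C)=CCC1C(=O)C=CC(C(=O)/C=C/c2ccc3c(c2)[C@@H](O)[C@H](C(C)(C)O)O3)=C1O | intermediate (not isolated)
17 | paratocarpin G, (E)-1-[2,4-dihydroxy-3-(3-methylbut-2-en-1-yl)phenyl]-3-[(2R,3R)-3-hydroxy-2-(2-hydroxypropan-2-yl)-2,3-dihydro-1-benzofuran-5-yl]prop-2-en-1-one | CC(C)=CCc1c(O)ccc(C(=O)/C=C/c2ccc3c(c2)[C@@H](O)[C@H](C(C)(C)O)O3)c1O | target

**Step count and risks**

Total step count: 9 (steps 1–5 for the benzofuran aldehyde, steps 6–7 for the acetophenone, steps 8–9 for union and completion).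
Longest linear sequence: 7 steps (1, 2, 3, 4, 5, 8, 9).

Steps most likely to fail:

1. Step 3 (ring contraction). Loss of a methyl proton from the bridged ion could outrun capture by water, or the triflate could ionise before water is present, so that the tertiary alcohol is not formed directly. Fallback, from 3 back to 6: the contraction would be run on purpose under anhydrous conditions (Tf2O, 2,6-lutidine, CH2Cl2, −78 → 0 °C). The same intermediates 4 and 5 should then collapse by elimination to (2S,3R)-3-[(4-methoxybenzyl)oxy]-2-(prop-1-en-2-yl)-2,3-dihydro-1-benzofuran-5-carbonitrile F1, which has the same spatial arrangement as 6; only the descriptor at C2 changes, through the priority rule. Markovnikov hydration of the 1,1-disubstituted alkene by hydrogen-atom transfer (Mukaiyama hydration: tris(dipivaloylmethanato)manganese, Mn(dpm)3, cat., PhSiH3, O2, iPrOH/CH2Cl2, 0 °C) would then give 6. The tertiary alcohol thus comes from an alkene and not from capture of a cation.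

2. Step 9 (late Claisen rearrangement). Migration to C5' in place of C3', loss of the tertiary allyl group as isoprene, or thermal closure of the 2'-hydroxychalcone to a flavanone could erode the last step on the most advanced material. Fallback, from 13 and 9 to 17: 13 would be rearranged at the acetophenone stage (PhMe, 120 °C) to 1-[2,4-dihydroxy-3-(3-methylbut-2-en-1-yl)phenyl]ethan-1-one F2, where regioisomers can be removed on a simple compound. The 4-OH would then be capped (allyl bromide, K2CO3, acetone, reflux) to give 1-[2-hydroxy-3-(3-methylbut-2-en-1-yl)-4-(prop-2-en-1-yloxy)phenyl]ethan-1-one F3. Claisen–Schmidt condensation of F3 with 9 (KOH, EtOH/H2O, rt) should give (E)-1-[2-hydroxy-3-(3-methylbut-2-en-1-yl)-4-(prop-2-en-1-yloxy)phenyl]-3-[(2R,3R)-3-hydroxy-2-(2-hydroxypropan-2-yl)-2,3-dihydro-1-benzofuran-5-yl]prop-2-en-1-one F4. The aryl allyl ether would be removed under non-acidic conditions (Pd(PPh3)4 cat., K2CO3, MeOH, rt) to reach 17.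

3. Step 2 (epoxide opening). Addition of the alkoxide to the nitrile during the prolonged warm, basic reaction, or incomplete trans selectivity, could lower the supply of 3. Fallback, from 2 back to 3: the epoxide would be hydrolysed under dilute acid (HClO4 cat., THF/H2O, 0 °C), with water attacking benzylic C4 with inversion, to give (3S,4R)-3,4-dihydroxy-2,2-dimethylchromane-6-carbonitrile F5. The less hindered and more acidic benzylic hydroxyl would then be alkylated selectively (NaH 1.05 equiv, 4-methoxybenzyl chloride, Bu4NI cat., DMF, −20 → 0 °C) to give 3; the C3 hydroxyl is flanked by the gem-dimethyl carbon and should react far more slowly.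

Further compounds
F1 | step 3 | (2S,3R)-3-[(4-methoxybenzyl)oxy]-2-(prop-1-en-2-yl)-2,3-dihydro-1-benzofuran-5-carbonitrile | N#Cc1ccc2c(c1)[C@@H](OCc1ccc(OC)cc1)[C@H](C(C)=C)O2
F2 | step 9 | 1-[2,4-dihydroxy-3-(3-methylbut-2-en-1-yl)phenyl]ethan-1-one | CC(=O)c1ccc(O)c(CC=C(C)C)c1O
F3 | step 9 | 1-[2-hydroxy-3-(3-methylbut-2-en-1-yl)-4-(prop-2-en-1-yloxy)phenyl]ethan-1-one | CC(=O)c1ccc(OCC=C)c(CC=C(C)C)c1O
F4 | step 9 | (E)-1-[2-hydroxy-3-(3-methylbut-2-en-1-yl)-4-(prop-2-en-1-yloxy)phenyl]-3-[(2R,3R)-3-hydroxy-2-(2-hydroxypropan-2-yl)-2,3-dihydro-1-benzofuran-5-yl]prop-2-en-1-one | C=CCOc1ccc(C(=O)/C=C/c2ccc3c(c2)[C@@H](O)[C@H](C(C)(C)O)O3)c(O)c1CC=C(C)C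
F5 | step 2 | (3S,4R)-3,4-dihydroxy-2,2-dimethylchromane-6-carbonitrile | CC1(C)Oc2ccc(C#N)cc2[C@@H](O)[C@@H]1O
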